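I reckon by one clock and not by a fitted scheme, since you want a quick number.

| setting | blue | grey | red | east | north-west | south-east |
|---|---|---|---|---|---|---|
| starting complex | 0.40 M | 0.20 M | 0.80 M | 0.40 M | 0.40 M (fed, over 1.5 h) | 0.40 M |
| incoming ligand | 0.32 M | 0.32 M | 0.32 M | 0.320 M (fed, over 1.5 h) | 0.320 M | 0.320 M |
| remark | run made earlier | run made earlier | run made earlier | all else is in the flask from the start; the feed brings no volume worth counting | all else is in the flask from the start; the feed brings no volume worth counting | everything together at the start |
| time |  |  |  | 2.0 h | 2.0 h | 2.0 h |

- blue (time / min: complex with one exchanged / %, complex with two exchanged / %): 30.0: 15.2, 4.6; 60.0: 17.5, 8.6; 90.0: 15.6, 10.8; 120: 13.7, 12.5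
- grey (time / min: complex with one exchanged / %, complex with two exchanged / %): 30.0: 18.0, 6.2; 60.0: 20.6, 12.1; 90.0: 20.4, 17.2; 120: 18.7, 19.9
- red (time / min: complex with one exchanged / %, complex with two exchanged / %): 15.0: 9.8, 1.9; 40.0: 11.2, 3.3; 80.0: 9.0, 4.9; 120: 6.2, 5.6

(each reading ± 0.3 percentage points)

- the flask that comes out highest in share of complex with one exchanged in complex with one exchanged plus complex with two exchanged, or "all alike" when all lie within 1.5 percentage points (east / north-west / south-east / all alike)
- share of complex with one exchanged in complex with one exchanged plus complex with two exchanged at the end, east
- share of complex with one exchanged in complex with one exchanged plus complex with two exchanged at the end, north-west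
- share of complex with one exchanged in complex with one exchanged plus complex with two exchanged at the end, south-east

- what was read earlier has a scatter of 0.3 percentage points, one standard deviation

1. I follow one molecule of complex with one exchanged. Once made, it waits, and one way on is to take incoming ligand and become complex with two exchanged. So I expect the asked share (the selectivity for the first exchange) to fall as molecules wait longer.

2. Blue shows this: the share is 76.8 % at 30.0 min and 52.3 % at 120 min. South-east has blue's recipe, so I take that last share for it.

3. A steady feed delivers its charge on average at half of the feed time, so on average the waiting starts later. I define the clock as the reading time minus half of the feed time, which is 75.0 min for both fed flasks.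

4. That clock falls midway between blue's readings at 60.0 min and 90.0 min, whose shares are 67.0 % and 59.1 %, so I give east and north-west about 63.1 %. The clock gives these two flasks the same number, so naming east as the top is a plain guess of mine.

5. The forecast says 62 % for east, 50 % for north-west and 52.3 % for south-east, with east highest, and notes “South-east simply repeats blue”. We part on north-west, where my number is higher.

The flasks give 63.5 % for east, 59.6 % for north-west and 53.2 % for south-east, so east stands highest.

    starting complex + complex with one exchanged → side product (k = 0.0300 L mol⁻¹ min⁻¹)
    starting complex + incoming ligand ⇌ leaving ligand + complex with one exchanged (K = 2.40, k = 0.0360 L mol⁻¹ min⁻¹)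
    leaving ligand → by-product carried off (k = 0.00970 min⁻¹)
    complex with two exchanged + incoming ligand ⇌ leaving ligand + complex with three exchanged (K = 1.30, k = 0.0460 L mol⁻¹ min⁻¹)
    complex with one exchanged + incoming ligand ⇌ leaving ligand + complex with two exchanged (K = 8.60, k = 0.0710 L mol⁻¹ min⁻¹)

My clock of 75.0 min gave 63.1 %, with east above that number and north-west below it. A neighbouring flask is south-east read at 50 min. It has no feed, so its clock is the reading time, and blue's line between its first two readings gives 70.3 %. That flask gives 68.8 %, with starting complex at 62.7 %.

The earlier runs and the new flask were computed for substances that don't exist, noise included.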